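The earlier runs and the new flask are calculated for substances that don't exist, noise included.

The ratio of the last to the first reading of first product in the green run is 0.392, and the next charge hangs on it. Which charge leaves most first product at 4.0 h?

| flask | starting material | coupling partner | remark | time |
|---|---|---|---|---|
| green | 0.10 M | 0.72 equiv | run made earlier |  |
| amber | 0.10 M | 3.1 equiv | run made earlier |  |
| zeta | 0.10 M | 0.500 equiv |  | 4.0 h |
| epsilon | 0.10 M | 2.00 equiv |  | 4.0 h |
| beta | 0.10 M | 2.50 equiv |  | 4.0 h |

| run | time / h | first product / % | double product / % |
|---|---|---|---|
| green | 0.500 | 44.4 | 1.7 |
| green | 1.00 | 39.3 | 4.3 |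
| green | 1.50 | 33.5 | 2.5 |
| green | 2.50 | 23.4 | 0.7 |
| green | 3.00 | 17.4 | 1.1 |
| amber | 0.250 | 33.9 | 57.8 |
| amber | 0.417 | 20.6 | 69.1 |
| amber | 0.833 | 8.8 | 80.0 |
| amber | 1.33 | 1.7 | 82.2 |
| amber | 3.00 | 0 | 86.3 |

(readings scatter by 1 percentage point)



- final first product, as a percentage of the starting material charged, for each flask in turn (zeta, epsilon, beta)

In the green run, double product stays between 0.7 % and 4.3 % while first product falls, so first product is leaving by some other way. Taken as exponential, that ratio gives the idle half-life, the time in which first product halves with little coupling going on: 1.85 h. This is a reading, with the scatter of its readings. In the amber run, with more partner than the double product takes, first product falls faster: a two-point average between 0.250 h and 0.833 h reads a half-life of 0.300 h, shorter than the idle one. So the choice of charge is a choice of clock.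

Zeta charges less partner than starting material, which makes partner the limiting reagent and puts zeta on the idle clock. Scaling the first green reading by the charge gives 30.8 % of first product at 0.500 h. The idle half-life then carries this to 8.31 % at 4.0 h. Epsilon and beta charge more partner than starting material, as amber did, and amber reads 1.7 % of first product at 1.33 h, before the time asked. The reckoning here therefore ranks zeta first and would charge 0.500 equiv.

The forecast gives 1 %, 11 % and 1 % for zeta, epsilon and beta, with epsilon on top. It calls the loss “roughly zero-order”, and there the two part.

The flasks give 8.96 %, 1.85 % and 0.277 %.

    starting material + coupling partner → first product (k = 0.0492 /M/s)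
    coupling partner + first product → double product (k = 0.00936 /M/s)
    starting material + double product → side product A (k = 0.00766 /M/s)
    first product → side product B (k = 1.18 × 10⁻⁴ /s)
    coupling partner ⇌ dormant form (K = 1.70, k = 6.55 × 10⁻⁴ /s)

In zeta, 20.0 % at 2.00 h carried by the idle half-life becomes 9.45 % at 4.00 h, against 8.96 % found, with free partner at 0.025 % of its charge. In epsilon, the same clock takes 10.5 % to 4.97 %, yet the flask holds 1.85 %, with free partner at 6.46 % of its charge. Part of the loss of first product in epsilon is due to the passing of first product into side product B: without that step, epsilon ends at 16.0 %. Another part comes from dormant form returning partner: without that back reaction, epsilon ends at 9.47 %.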